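**Strategy.** Everything rests on a type 1 intramolecular Diels–Alder reaction (labdane numbering). It exploits that ring B (C5–C6–C7–C8–C9–C10) is a cyclohexene sharing its C5–C10 bond with ring A. An acyclic trienoyl oxazolidinone, whose C5=C6–C7=C8 diene and C9=C10 alkene are linked by the C4–C3–C2–C1 chain, closes both rings in one operation by forming C8–C9 and C5–C10. The endo transition state, the E alkene and the (S)-benzyl auxiliary set C5, C9 and C10 together (trans fusion, angular methyl cis to the C9 chain). The Diels–Alder alkene (C6=C7) is moved later into conjugation (C7=C8) when C17 is oxidised; two B-alkyl Suzuki couplings build both trisubstituted E alkenes.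

Key step: step 8

Remark: labdane numbering is used throughout (ring A C1–C5 and C10; ring B C5–C10; side chain C11–C16 on C9; C17 on C8; C18 and C19 on C4; C20 on C10). The target SMILES is read as the normal labdane series (5S,9R,10S: H-5 α, H-9 α, CH3-20 β, 13E). Compounds 1, 2, 6, 8, 12 and 13 are taken as commercial.

**Step 1**
Reactants: 1 2,2-dimethylpent-4-enal; 2 triethyl (E)-4-phosphonobut-2-enoate
Product: 3 ethyl (2E,4E)-6,6-dimethylnona-2,4,8-trienoate
Conditions: LiN(SiMe3)2, THF, −78 °C to rt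
Reagents that add atoms: none
Why: Horner–Wadsworth–Emmons olefination with the vinylogous phosphonate anion; the non-enolisable α-quaternary aldehyde and the reversible addition of the stabilised anion should give the (2E,4E)-dienoate, the isolated vinyl group being inert.

**Step 2**
Reactants: 3 ethyl (2E,4E)-6,6-dimethylnona-2,4,8-trienoate
Product: 4 (2E,4E)-6,6-dimethylnona-2,4,8-trien-1-ol
Conditions: i-Bu2AlH (DIBAL-H), CH2Cl2, −78 °C
Reagents that add atoms: none
Why: 1,2-Reduction of the conjugated ester by the aluminium hydride at low temperature should stop cleanly at the dienyl alcohol without touching any alkene.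

**Step 3**
Reactants: 4 (2E,4E)-6,6-dimethylnona-2,4,8-trien-1-ol
Product: 5 tert-butyl{[(2E,4E)-6,6-dimethylnona-2,4,8-trien-1-yl]oxy}dimethylsilane
Conditions: TBSCl, imidazole, CH2Cl2, 0 °C to rt
Reagents that add atoms: tert-butyldimethylsilyl chloride, CC(C)(C)[Si](C)(C)Cl
Why: Standard silylation of a primary alcohol; the silyl ether keeps the diene electron-rich and non-chelating for the Lewis-acid step and tolerates base, hydride and palladium.

**Step 4**
Reactants: 6 methyl 3-oxobutanoate
Product: 7 methyl (E)-3-(trifluoromethylsulfonyloxy)but-2-enoate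
Conditions: Tf2O, aq. Me4NOH, hexane, 5 °C
Reagents that add atoms: trifluoromethanesulfonic anhydride, O=S(=O)(OS(=O)(=O)C(F)(F)F)C(F)(F)F
Why: Stereoselective enol triflation of a β-keto ester: with the non-coordinating tetramethylammonium counter-ion the enolate reacts in its extended, non-chelated form, so the triflate should end trans to the ester (E).

**Step 5**
Reactants: 5 tert-butyl{[(2E,4E)-6,6-dimethylnona-2,4,8-trien-1-yl]oxy}dimethylsilane; 8 9-borabicyclo[3.3.1]nonane (9-BBN); 7 methyl (E)-3-(trifluoromethylsulfonyloxy)but-2-enoate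
Product: 10 methyl (2E,8E,10E)-12-(tert-butyldimethylsilyloxy)-3,7,7-trimethyldodeca-2,8,10-trienoate, via B-alkyl-9-BBN borane 9 (not isolated)
Conditions: 9-BBN, THF, 0 °C to rt; then 7, Pd(dppf)Cl2 (cat.), AsPh3, aq. K3PO4, DMF, rt
Reagents that add atoms: none
Why: 9-BBN should hydroborate only the monosubstituted alkene (anti-Markovnikov; the internal conjugated diene is much slower), and the B-alkyl Suzuki–Miyaura coupling with the enol triflate proceeds with retention, fixing the E geometry of the future C9=C10 bond (chain trans to the ester).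

**Step 6**
Reactants: 10 methyl (2E,8E,10E)-12-(tert-butyldimethylsilyloxy)-3,7,7-trimethyldodeca-2,8,10-trienoate
Product: 11 (2E,8E,10E)-12-(tert-butyldimethylsilyloxy)-3,7,7-trimethyldodeca-2,8,10-trienoic acid
Conditions: LiOH, THF/MeOH/H2O, 40 °C; then cold dilute HCl to pH 4
Reagents that add atoms: lithium hydroxide, [Li+].[OH-]
Why: Saponification of the methyl ester; the primary silyl ether and the alkene geometries should tolerate aqueous LiOH.

**Step 7**
Reactants: 11 (2E,8E,10E)-12-(tert-butyldimethylsilyloxy)-3,7,7-trimethyldodeca-2,8,10-trienoic acid; 12 pivaloyl chloride; 13 (S)-4-benzyloxazolidin-2-one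
Product: 15 (S)-4-benzyl-3-[(2E,8E,10E)-12-(tert-butyldimethylsilyloxy)-3,7,7-trimethyldodeca-2,8,10-trienoyl]oxazolidin-2-one, via mixed pivalic anhydride 14 (not isolated)
Conditions: 12, Et3N, THF, −20 °C; then LiCl, 13, rt
Reagents that add atoms: none
Why: N-Acylation of the oxazolidinone through the mixed anhydride under LiCl/Et3N; attack should occur at the enoyl carbonyl because the pivaloyl carbonyl is shielded by its tert-butyl group.

**Step 8**
Reactants: 15 (S)-4-benzyl-3-[(2E,8E,10E)-12-(tert-butyldimethylsilyloxy)-3,7,7-trimethyldodeca-2,8,10-trienoyl]oxazolidin-2-one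
Product: 16 (S)-4-benzyl-3-[17-(tert-butyldimethylsilyloxy)-12,13,14,15,16-pentanorlabd-6-en-11-oyl]oxazolidin-2-one (5α-H, 8α-H, 9α-H, 10β-CH3)
Conditions: Me2AlCl (1.5 equiv), CH2Cl2, −30 to 0 °C
Reagents that add atoms: none
Why: Chelation of the aluminium centre by both imide carbonyls gives a cationic, s-cis-locked enoyl dienophile that should undergo an asynchronous concerted type 1 intramolecular Diels–Alder reaction with the tethered (E,E)-diene; the closest known reaction type is the Lewis-acid-promoted cycloaddition of (2E,8E,10E)-undecatrienoyl oxazolidinones, applied here to a β-methyl dienophile. Ring B is the new cyclohexene of the [4+2] union (bonds C8–C9 and C5–C10), and ring A closes in the same event as the six-membered tether ring (C10–C1–C2–C3–C4–C5) in the fused mode through the C5–C10 bond. The endo transition state (imide carbonyl under the diene, tether in a chair) makes the ring fusion trans (H-5 α, CH3-20 β); the E geometry of the C9=C10 alkene is transferred suprafacially so that the acyl carbon C11 on C9 is cis to CH3-20 (H-9 α); the E geometry of the diene terminus puts CH2OTBS on C8 cis to C11, a centre that is erased later. The absolute configuration comes from the (S)-benzyl group, which covers the Cα-re face of the chelated s-cis imide so that the diene adds to the Cα-si face at C9. The step needs endo over exo and one π-face; the chelate secures both, while the gem-dimethyl group at C4 (Thorpe–Ingold effect) and the electron-rich silyloxymethyl diene offset the lower reactivity of the β,β-disubstituted dienophile.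

**Step 9**
Reactants: 16 (S)-4-benzyl-3-[17-(tert-butyldimethylsilyloxy)-12,13,14,15,16-pentanorlabd-6-en-11-oyl]oxazolidin-2-one
Product: 17 17-(tert-butyldimethylsilyloxy)-12,13,14,15,16-pentanorlabd-6-en-11-ol (5α-H, 8α-H, 9α-H, 10β-CH3)
Conditions: LiBH4, MeOH (1 equiv), THF, 0 °C to rt
Reagents that add atoms: none
Why: Reductive removal of the auxiliary: LiBH4 should reduce the lithium-chelated exocyclic imide carbonyl to the primary alcohol, leaving silyl ether, alkene and all stereocentres untouched.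

**Step 10**
Reactants: 17 17-(tert-butyldimethylsilyloxy)-12,13,14,15,16-pentanorlabd-6-en-11-ol
Product: 18 17-(tert-butyldimethylsilyloxy)-12,13,14,15,16-pentanorlabd-6-en-11-al (5α-H, 8α-H, 9α-H, 10β-CH3)
Conditions: Dess–Martin periodinane, NaHCO3, CH2Cl2, 0 °C to rt
Reagents that add atoms: none
Why: Dess–Martin oxidation under buffered, non-basic conditions should give the aldehyde without epimerising C9.

**Step 11**
Reactants: 18 17-(tert-butyldimethylsilyloxy)-12,13,14,15,16-pentanorlabd-6-en-11-al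
Product: 19 17-(tert-butyldimethylsilyloxy)-13,14,15,16-tetranorlabda-6,11-diene (5α-H, 8α-H, 9α-H, 10β-CH3)
Conditions: Ph3PCH3Br, KN(SiMe3)2, THF, 0 °C; then 18, −78 to 0 °C
Reagents that add atoms: methyltriphenylphosphonium bromide, C[P+](c1ccccc1)(c1ccccc1)c1ccccc1.[Br-]
Why: Wittig methylenation with the small non-stabilised ylide at low temperature should convert the hindered aldehyde into the terminal C11=C12 alkene faster than enolisation at C9.

**Step 12**
Reactants: 19 17-(tert-butyldimethylsilyloxy)-13,14,15,16-tetranorlabda-6,11-diene; 8 9-borabicyclo[3.3.1]nonane (9-BBN); 7 methyl (E)-3-(trifluoromethylsulfonyloxy)but-2-enoate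
Product: 21 methyl 17-(tert-butyldimethylsilyloxy)labda-6,13E-dien-15-oate (5α-H, 8α-H, 9α-H, 10β-CH3), via B-alkyl-9-BBN borane 20 (not isolated)
Conditions: 9-BBN, THF, rt to 50 °C; then 7, Pd(dppf)Cl2 (cat.), AsPh3, aq. K3PO4, DMF, rt
Reagents that add atoms: none
Why: 9-BBN should add only to the terminal vinyl group (the cis-disubstituted ring alkene is far slower), and the B-alkyl Suzuki–Miyaura coupling with E-triflate 7 forms C12–C13 with retention, setting the 13E alkene.

**Step 13**
Reactants: 21 methyl 17-(tert-butyldimethylsilyloxy)labda-6,13E-dien-15-oate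
Product: 22 17-(tert-butyldimethylsilyloxy)labda-6,13E-dien-15-ol (5α-H, 8α-H, 9α-H, 10β-CH3)
Conditions: i-Bu2AlH (DIBAL-H), CH2Cl2, −78 °C
Reagents that add atoms: none
Why: 1,2-Reduction of the only ester in the molecule by the aluminium hydride should give the E allylic alcohol without alkene migration.

**Step 14**
Reactants: 22 17-(tert-butyldimethylsilyloxy)labda-6,13E-dien-15-ol
Product: 23 15-acetoxy-17-(tert-butyldimethylsilyloxy)labda-6,13E-diene (5α-H, 8α-H, 9α-H, 10β-CH3)
Conditions: Ac2O, pyridine, DMAP (cat.), CH2Cl2, 0 °C to rt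
Reagents that add atoms: acetic anhydride, CC(=O)OC(C)=O
Why: DMAP-catalysed acetylation of the only free hydroxyl group.

**Step 15**
Reactants: 23 15-acetoxy-17-(tert-butyldimethylsilyloxy)labda-6,13E-diene
Product: 24 15-acetoxylabda-6,13E-dien-17-ol (5α-H, 8α-H, 9α-H, 10β-CH3)
Conditions: HF·pyridine, pyridine, THF, 0 °C to rt
Reagents that add atoms: none
Why: Fluoride-mediated desilylation of the primary silyl ether; buffered HF·pyridine should leave the allylic acetate and both alkenes intact.

**Step 16**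
Reactants: 24 15-acetoxylabda-6,13E-dien-17-ol
Product: 26 15-acetoxylabda-7,13E-dien-17-al (5α-H, 9α-H, 10β-CH3), via β,γ-unsaturated aldehyde 25 (not isolated)
Conditions: Dess–Martin periodinane, NaHCO3, CH2Cl2, 0 °C; aqueous work-up; then DBU, CH2Cl2, rt
Reagents that add atoms: none
Why: Dess–Martin oxidation followed by base-mediated isomerisation through the dienolate (deprotonation at C8, reprotonation at C6) should give the thermodynamically favoured conjugated trisubstituted enal; C9–H lies at a cross-conjugated position and is not acidified, so C9 is retained.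

**Step 17**
Reactants: 26 15-acetoxylabda-7,13E-dien-17-al
Product: 27 15-acetoxylabda-7,13E-dien-17-oic acid (target)
Conditions: NaClO2, NaH2PO4, 2-methyl-2-butene, t-BuOH/H2O, rt
Reagents that add atoms: sodium chlorite, [Na+].[O-]Cl=O
Why: Pinnick oxidation of the enal to the acid; 2-methyl-2-butene scavenges hypochlorous acid so that both trisubstituted alkenes and the acetate should survive.

**Compound list**

1 | 2,2-dimethylpent-4-enal | C=CCC(C)(C)C=O | starting material
2 | triethyl (E)-4-phosphonobut-2-enoate | CCOC(=O)/C=C/CP(=O)(OCC)OCC | starting material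
3 | ethyl (2E,4E)-6,6-dimethylnona-2,4,8-trienoate | CCOC(=O)/C=C/C=C/C(C)(C)CC=C | intermediate
4 | (2E,4E)-6,6-dimethylnona-2,4,8-trien-1-ol | OC/C=C/C=C/C(C)(C)CC=C | intermediate
5 | tert-butyl{[(2E,4E)-6,6-dimethylnona-2,4,8-trien-1-yl]oxy}dimethylsilane | CC(C)(C)[Si](C)(C)OC/C=C/C=C/C(C)(C)CC=C | intermediate
6 | methyl 3-oxobutanoate | COC(=O)CC(C)=O | starting material
7 | methyl (E)-3-(trifluoromethylsulfonyloxy)but-2-enoate | COC(=O)/C=C(\C)OS(=O)(=O)C(F)(F)F | intermediate
8 | 9-borabicyclo[3.3.1]nonane (9-BBN) | B1C2CCCC1CCC2 | starting material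
9 | 9-[(5E,7E)-9-(tert-butyldimethylsilyloxy)-4,4-dimethylnona-5,7-dien-1-yl]-9-borabicyclo[3.3.1]nonane | CC(C)(C)[Si](C)(C)OC/C=C/C=C/C(C)(C)CCCB1C2CCCC1CCC2 | intermediate
10 | methyl (2E,8E,10E)-12-(tert-butyldimethylsilyloxy)-3,7,7-trimethyldodeca-2,8,10-trienoate | COC(=O)/C=C(\C)CCCC(C)(C)/C=C/C=C/CO[Si](C)(C)C(C)(C)C | intermediate
11 | (2E,8E,10E)-12-(tert-butyldimethylsilyloxy)-3,7,7-trimethyldodeca-2,8,10-trienoic acid | OC(=O)/C=C(\C)CCCC(C)(C)/C=C/C=C/CO[Si](C)(C)C(C)(C)C | intermediate
12 | pivaloyl chloride | CC(C)(C)C(Cl)=O | starting material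
13 | (S)-4-benzyloxazolidin-2-one | O=C1N[C@@H](Cc2ccccc2)CO1 | starting material
14 | (2E,8E,10E)-12-(tert-butyldimethylsilyloxy)-3,7,7-trimethyldodeca-2,8,10-trienoic pivalic anhydride | CC(C)(C)C(=O)OC(=O)/C=C(\C)CCCC(C)(C)/C=C/C=C/CO[Si](C)(C)C(C)(C)C | intermediate
15 | (S)-4-benzyl-3-[(2E,8E,10E)-12-(tert-butyldimethylsilyloxy)-3,7,7-trimethyldodeca-2,8,10-trienoyl]oxazolidin-2-one | O=C(/C=C(\C)CCCC(C)(C)/C=C/C=C/CO[Si](C)(C)C(C)(C)C)N1[C@@H](Cc2ccccc2)COC1=O | intermediate
16 | (S)-4-benzyl-3-[17-(tert-butyldimethylsilyloxy)-12,13,14,15,16-pentanorlabd-6-en-11-oyl]oxazolidin-2-one (5α-H, 8α-H, 9α-H, 10β-CH3) | O=C([C@H]1[C@@H](CO[Si](C)(C)C(C)(C)C)C=C[C@H]2C(C)(C)CCC[C@]12C)N3[C@@H](Cc4ccccc4)COC3=O | intermediate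
17 | 17-(tert-butyldimethylsilyloxy)-12,13,14,15,16-pentanorlabd-6-en-11-ol (5α-H, 8α-H, 9α-H, 10β-CH3) | OC[C@H]1[C@@H](CO[Si](C)(C)C(C)(C)C)C=C[C@H]2C(C)(C)CCC[C@]12C | intermediate
18 | 17-(tert-butyldimethylsilyloxy)-12,13,14,15,16-pentanorlabd-6-en-11-al (5α-H, 8α-H, 9α-H, 10β-CH3) | O=C[C@H]1[C@@H](CO[Si](C)(C)C(C)(C)C)C=C[C@H]2C(C)(C)CCC[C@]12C | intermediate
19 | 17-(tert-butyldimethylsilyloxy)-13,14,15,16-tetranorlabda-6,11-diene (5α-H, 8α-H, 9α-H, 10β-CH3) | C=C[C@H]1[C@@H](CO[Si](C)(C)C(C)(C)C)C=C[C@H]2C(C)(C)CCC[C@]12C | intermediate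
20 | 12-(9-borabicyclo[3.3.1]nonan-9-yl)-17-(tert-butyldimethylsilyloxy)-13,14,15,16-tetranorlabd-6-ene (5α-H, 8α-H, 9α-H, 10β-CH3) | B3(C4CCCC3CCC4)CC[C@H]1[C@@H](CO[Si](C)(C)C(C)(C)C)C=C[C@H]2C(C)(C)CCC[C@]12C | intermediate
21 | methyl 17-(tert-butyldimethylsilyloxy)labda-6,13E-dien-15-oate (5α-H, 8α-H, 9α-H, 10β-CH3) | COC(=O)/C=C(\C)CC[C@H]1[C@@H](CO[Si](C)(C)C(C)(C)C)C=C[C@H]2C(C)(C)CCC[C@]12C | intermediate
22 | 17-(tert-butyldimethylsilyloxy)labda-6,13E-dien-15-ol (5α-H, 8α-H, 9α-H, 10β-CH3) | OC/C=C(\C)CC[C@H]1[C@@H](CO[Si](C)(C)C(C)(C)C)C=C[C@H]2C(C)(C)CCC[C@]12C | intermediate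
23 | 15-acetoxy-17-(tert-butyldimethylsilyloxy)labda-6,13E-diene (5α-H, 8α-H, 9α-H, 10β-CH3) | CC(=O)OC/C=C(\C)CC[C@H]1[C@@H](CO[Si](C)(C)C(C)(C)C)C=C[C@H]2C(C)(C)CCC[C@]12C | intermediate
24 | 15-acetoxylabda-6,13E-dien-17-ol (5α-H, 8α-H, 9α-H, 10β-CH3) | CC(=O)OC/C=C(\C)CC[C@H]1[C@@H](CO)C=C[C@H]2C(C)(C)CCC[C@]12C | intermediate
25 | 15-acetoxylabda-6,13E-dien-17-al (5α-H, 8α-H, 9α-H, 10β-CH3) | CC(=O)OC/C=C(\C)CC[C@H]1[C@@H](C=O)C=C[C@H]2C(C)(C)CCC[C@]12C | intermediate
26 | 15-acetoxylabda-7,13E-dien-17-al (5α-H, 9α-H, 10β-CH3) | CC(=O)OC/C=C(\C)CC[C@H]1C(C=O)=CC[C@H]2C(C)(C)CCC[C@]12C | intermediate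
27 | 15-acetoxylabda-7,13E-dien-17-oic acid; (1R,4aS,8aS)-1-[(E)-5-acetoxy-3-methylpent-3-enyl]-5,5,8a-trimethyl-1,4,4a,5,6,7,8,8a-octahydronaphthalene-2-carboxylic acid | CC(=O)OC/C=C(\C)CC[C@H]1C(C(=O)O)=CC[C@H]2C(C)(C)CCC[C@]12C | target

**Step count.** Total: 17 steps. Longest linear sequence: 16 steps (steps 1–3 and 5–17; step 4 is a one-step side branch).

**Steps most likely to fail**

1. Step 8 (key step). The β,β-disubstituted dienophile may react too slowly. Methyl transfer from aluminium, E/Z equilibration of the activated C9=C10 bond or ionisation of the dienyl silyl ether could then compete. The 1,3-diaxial methyl/methyl contact that develops between C10 and C4 may also erode the endo (trans-fusion) preference. Fallback, setting out from 10 and returning at 18: ester 10 would be reduced with i-Bu2AlH to (2E,8E,10E)-12-(tert-butyldimethylsilyloxy)-3,7,7-trimethyldodeca-2,8,10-trien-1-ol F1 and oxidised with MnO2 to (2E,8E,10E)-12-(tert-butyldimethylsilyloxy)-3,7,7-trimethyldodeca-2,8,10-trienal F2. Iminium-ion catalysis of the intramolecular Diels–Alder reaction by the triflic acid salt of (2S,5S)-5-benzyl-2-tert-butyl-3-methylimidazolidin-4-one (MeCN/H2O, −20 to 5 °C) should then give aldehyde 18 directly, because the benzyl group of this amine covers the Cα-re face of the iminium ion as the auxiliary does in step 8. Steps 6, 7, 9 and 10 fall away.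

2. Step 9. Hydride may attack the ring carbonyl of the auxiliary (endocyclic cleavage), or reduction may stall, because the exocyclic acyl carbon lies between a quaternary and a tertiary centre. Fallback, setting out from 16 and returning at 18: imide 16 would be opened with EtSLi (EtSH, n-BuLi, THF, 0 °C), a soft nucleophile that attacks only the exocyclic carbonyl, to S-ethyl 17-(tert-butyldimethylsilyloxy)-12,13,14,15,16-pentanorlabd-6-ene-11-thioate F3. Reduction of the thioester with i-Bu2AlH at −78 °C should give aldehyde 18; step 10 falls away.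

3. Step 12. Hydroboration of the neopentyl-type vinyl group and transmetalation of the hindered alkylborane may be slow, so that base hydrolysis of the β-triflyloxy enoate or protodeboronation takes over. Fallback, setting out from 19 and returning at 21: hydroboration of 19 with 9-BBN followed by NaOH/H2O2 oxidation would give 17-(tert-butyldimethylsilyloxy)-13,14,15,16-tetranorlabd-6-en-12-ol F4. Appel iodination (I2, PPh3, imidazole) would give 12-iodo-17-(tert-butyldimethylsilyloxy)-13,14,15,16-tetranorlabd-6-ene F5. Zinc insertion (Zn dust, LiCl, THF) would give the alkylzinc iodide [17-(tert-butyldimethylsilyloxy)-13,14,15,16-tetranorlabd-6-en-12-yl]zinc iodide F6, and Negishi coupling with triflate 7 (Pd(PPh3)4, THF, rt) should give ester 21 with retention of the E geometry.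

**Further compounds**

F1 | step 8 | (2E,8E,10E)-12-(tert-butyldimethylsilyloxy)-3,7,7-trimethyldodeca-2,8,10-trien-1-ol | OC/C=C(\C)CCCC(C)(C)/C=C/C=C/CO[Si](C)(C)C(C)(C)C
F2 | step 8 | (2E,8E,10E)-12-(tert-butyldimethylsilyloxy)-3,7,7-trimethyldodeca-2,8,10-trienal | O=C/C=C(\C)CCCC(C)(C)/C=C/C=C/CO[Si](C)(C)C(C)(C)C
F3 | step 9 | S-ethyl 17-(tert-butyldimethylsilyloxy)-12,13,14,15,16-pentanorlabd-6-ene-11-thioate (5α-H, 8α-H, 9α-H, 10β-CH3) | CCSC(=O)[C@H]1[C@@H](CO[Si](C)(C)C(C)(C)C)C=C[C@H]2C(C)(C)CCC[C@]12C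
F4 | step 12 | 17-(tert-butyldimethylsilyloxy)-13,14,15,16-tetranorlabd-6-en-12-ol (5α-H, 8α-H, 9α-H, 10β-CH3) | OCC[C@H]1[C@@H](CO[Si](C)(C)C(C)(C)C)C=C[C@H]2C(C)(C)CCC[C@]12C
F5 | step 12 | 12-iodo-17-(tert-butyldimethylsilyloxy)-13,14,15,16-tetranorlabd-6-ene (5α-H, 8α-H, 9α-H, 10β-CH3) | ICC[C@H]1[C@@H](CO[Si](C)(C)C(C)(C)C)C=C[C@H]2C(C)(C)CCC[C@]12C
F6 | step 12 | [17-(tert-butyldimethylsilyloxy)-13,14,15,16-tetranorlabd-6-en-12-yl]zinc iodide (5α-H, 8α-H, 9α-H, 10β-CH3) | I[Zn]CC[C@H]1[C@@H](CO[Si](C)(C)C(C)(C)C)C=C[C@H]2C(C)(C)CCC[C@]12C
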